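The target is the 15‑oleate of isocupressic acid; labdane locants are used (ring A = C1–C5 + C10, ring B = C5–C10, C17 = CH2 on C8, C19 = carboxyl on C4, C20 = CH3 on C10). Last cuts: the C19 tert‑butyl ester, the oleate at O15, and the C13–C16 end of the side chain (acetylide alkylation at C12, then Zr‑catalysed carboalumination/hydroxymethylation).
C4 (CH3, CO2R) and H‑5 are traced back to a reductive methylation of a bicyclic C4=C5 conjugated ester, so the bicycle itself carries only C9 and C10 as stereocentres.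
Key disconnection: the bonds C5–C10 and C7–C8 are cut together, which opens both rings to an acyclic enyne ester; in the forward sense ring A closes first (tertiary C10 radical to C5, 6‑endo) and ring B second (C7 radical to the alkyne carbon C8, 6‑exo‑dig).
Feature that makes this possible: the C19 carboxyl on C4 sits next to the ring‑fusion carbon C5 of ring A, and C5 is joined through the two ring B methylenes C6–C7 to the methylidene carbon C8. C19 turns C4=C5 into a radical acceptor, C6 and C7 are brought in as a spiro‑cyclopropane on C5 (temporary bond C5–C7) whose strain‑driven opening carries the radical from C4 to C7, and C8=C17 is what an ethynyl group leaves behind.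
The cascade precursor has a single stereocentre (C9), set by a Johnson–Claisen rearrangement of an allylic alcohol that comes from an enantioselective alkylzinc addition to an enynal; the cyclopropylidene ester is installed last by a Wittig reaction on an α‑keto ester.

Key step: step 10

Assumption: the (1S,2S)‑bis(sulfonamide) ligand of step 2 is taken to deliver the alkyl group to the Re face of enal 3 (the usual sense for this catalyst class); if the sense is the opposite, its enantiomer is used.

Step 1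
Reactants: 1 3-(trimethylsilyl)prop-2-ynal; 2 2-(triphenyl-λ5-phosphanylidene)propanal
Product: 3 (2E)-2-methyl-5-(trimethylsilyl)pent-2-en-4-ynal
Conditions: PhMe, 80 °C
Reagents that add atoms: none
Why: Wittig olefination with a formyl‑stabilised ylide, which should give the (E)‑enal (alkynyl trans to CHO) through the more stable oxaphosphetane; no stereocentre is formed.

Step 2
Reactants: 4 tert-butyl 4-iodobutanoate; 3 (2E)-2-methyl-5-(trimethylsilyl)pent-2-en-4-ynal
Product: 6 tert-butyl (5R,6E)-5-hydroxy-6-methyl-9-(trimethylsilyl)non-6-en-8-ynoate, via bis(4-tert-butoxy-4-oxobutyl)zinc 5 (not isolated)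
Conditions: Et2Zn, CuI (cat.), 50 °C, then vacuum; Ti(OiPr)4, (1S,2S)-1,2-bis(trifluoromethanesulfonamido)cyclohexane (8 mol %), PhMe, −20 °C; aq NH4Cl
Reagents that add atoms: none
Why: Iodine–zinc exchange gives the functionalised dialkylzinc 5, whose titanium/bis(sulfonamide)‑catalysed enantioselective 1,2‑addition to the α‑branched enal sets the carbinol centre C1 (R) by ligand control, the tert‑butyl ester keeping the δ‑hydroxy ester from lactonising.

Step 3
Reactants: 6 tert-butyl (5R,6E)-5-hydroxy-6-methyl-9-(trimethylsilyl)non-6-en-8-ynoate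
Product: 8 1-tert-butyl 9-ethyl (5E,7R)-6-methyl-7-[(trimethylsilyl)ethynyl]non-5-enedioate, via mixed ketene acetal 7 (not isolated)
Conditions: MeC(OEt)3, EtCO2H (cat.), 135 °C, ethanol distilled off
Reagents that add atoms: triethyl orthoacetate CC(OCC)(OCC)OCC
Why: Johnson orthoester Claisen rearrangement, in which the chair transition state with the C2 chain equatorial delivers C11 to C9 on the face that the C1–O bond leaves, so that the C1 configuration is transferred to C9 and the new C1=C10 alkene is (E).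

Step 4
Reactants: 8 1-tert-butyl 9-ethyl (5E,7R)-6-methyl-7-[(trimethylsilyl)ethynyl]non-5-enedioate
Product: 9 tert-butyl (5E,7R)-9-hydroxy-6-methyl-7-[(trimethylsilyl)ethynyl]non-5-enoate
Conditions: LiBH4, Et2O/THF, 0 °C → rt
Reagents that add atoms: none
Why: Chemoselective hydride reduction, since LiBH4 reduces the unhindered ethyl ester at C12 far faster than the tert‑butyl ester; no stereocentre is touched.

Step 5
Reactants: 9 tert-butyl (5E,7R)-9-hydroxy-6-methyl-7-[(trimethylsilyl)ethynyl]non-5-enoate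
Product: 10 tert-butyl (5E,7R)-6-methyl-9-{[tri(propan-2-yl)silyl]oxy}-7-[(trimethylsilyl)ethynyl]non-5-enoate
Conditions: i-Pr3SiCl, imidazole, DMF, rt
Reagents that add atoms: chlorotri(propan-2-yl)silane CC(C)[Si](Cl)(C(C)C)C(C)C
Why: Silylation of the primary alcohol masks O12 for the enolate, oxidation, radical and dissolving‑metal steps that follow.

Step 6
Reactants: 10 tert-butyl (5E,7R)-6-methyl-9-{[tri(propan-2-yl)silyl]oxy}-7-[(trimethylsilyl)ethynyl]non-5-enoate
Product: 12 tert-butyl (5E,7R)-2-hydroxy-6-methyl-9-{[tri(propan-2-yl)silyl]oxy}-7-[(trimethylsilyl)ethynyl]non-5-enoate, via potassium ester enolate 11 (not isolated)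
Conditions: KN(SiMe3)2, THF, −78 °C; 2-(phenylsulfonyl)-3-phenyloxaziridine; aq NH4Cl
Reagents that add atoms: 2-(phenylsulfonyl)-3-phenyloxaziridine O=S(=O)(N1OC1c1ccccc1)c1ccccc1
Why: Enolate hydroxylation with an N‑sulfonyloxaziridine at C4; the configuration of the new carbinol does not matter because it is oxidised in step 7.

Step 7
Reactants: 12 tert-butyl (5E,7R)-2-hydroxy-6-methyl-9-{[tri(propan-2-yl)silyl]oxy}-7-[(trimethylsilyl)ethynyl]non-5-enoate
Product: 13 tert-butyl (5E,7R)-6-methyl-2-oxo-9-{[tri(propan-2-yl)silyl]oxy}-7-[(trimethylsilyl)ethynyl]non-5-enoate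
Conditions: Dess–Martin periodinane, CH2Cl2, rt
Reagents that add atoms: none
Why: Dess–Martin oxidation of the secondary α‑hydroxy ester to the α‑keto ester under neutral conditions that leave the silyl groups and the C9 centre untouched.

Step 8
Reactants: 13 tert-butyl (5E,7R)-6-methyl-2-oxo-9-{[tri(propan-2-yl)silyl]oxy}-7-[(trimethylsilyl)ethynyl]non-5-enoate
Product: 14 tert-butyl (5E,7R)-2-cyclopropylidene-6-methyl-9-{[tri(propan-2-yl)silyl]oxy}-7-[(trimethylsilyl)ethynyl]non-5-enoate
Conditions: cyclopropyltriphenylphosphonium bromide, KN(SiMe3)2, THF, 0 °C; then 13, 0 → 50 °C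
Reagents that add atoms: cyclopropyltriphenylphosphonium bromide [Br-].C1CC1[P+](c1ccccc1)(c1ccccc1)c1ccccc1
Why: Wittig olefination of the highly electrophilic keto carbonyl with the non‑stabilised cyclopropylidene ylide gives the tetrasubstituted alkylidenecyclopropane, for which no alkene geometry arises because the two ring CH2 groups are equivalent.

Step 9
Reactants: 14 tert-butyl (5E,7R)-2-cyclopropylidene-6-methyl-9-{[tri(propan-2-yl)silyl]oxy}-7-[(trimethylsilyl)ethynyl]non-5-enoate
Product: 15 tert-butyl (5E,7S)-2-cyclopropylidene-7-ethynyl-6-methyl-9-{[tri(propan-2-yl)silyl]oxy}non-5-enoate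
Conditions: Bu4NF, AcOH (1:1), THF, 0 °C
Reagents that add atoms: none
Why: Fluoride‑induced protodesilylation of the alkynylsilane, buffered with acetic acid so that the strained Michael acceptor and the triisopropylsilyl ether survive (the C9 descriptor changes only because the priorities change).

Step 10
Reactants: 15 tert-butyl (5E,7S)-2-cyclopropylidene-7-ethynyl-6-methyl-9-{[tri(propan-2-yl)silyl]oxy}non-5-enoate
Product: 20 tert-butyl (4aR,5S)-4a-methyl-6-methylidene-5-(2-{[tri(propan-2-yl)silyl]oxy}ethyl)-2,3,4,4a,5,6,7,8-octahydronaphthalene-1-carboxylate, via tertiary C10 radical 16 (not isolated), via spirocyclic α-ester radical 17 (not isolated), via primary C7 radical 18 (not isolated), via vinyl radical 19 (not isolated)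
Conditions: Fe(acac)3 (3 equiv), PhSiH3 (slow addition), EtOH/(CH2OH)2 (5:1), 0.005 M, 60 °C
Reagents that add atoms: none
Why: Proposed new method: the iron hydride formed from Fe(acac)3 and PhSiH3 transfers a hydrogen atom to C1 of the trisubstituted alkene, and the tertiary C10 radical 16 adds to C5, the ring carbon of the cyclopropylidene ester, to close ring A and make the C5–C10 bond; the α‑ester cyclopropylcarbinyl radical 17 then opens with loss of ring strain to the primary C7 radical 18 and the conjugated C4=C5 ester, and 18 adds to the inner alkyne carbon C8 to make the C7–C8 bond and ring B, the vinyl radical 19 taking a hydrogen atom from the silane or the solvent to leave the C8=C17 methylidene. The closest known reaction types are the hydrogen‑atom‑transfer‑initiated radical conjugate (Giese) cyclisation of alkenes onto unsaturated esters and the radical cyclisation onto methylenecyclopropanes that is followed by cyclopropylcarbinyl ring opening and capture of the new radical by an alkyne; what is new is their union on a 2‑cyclopropylidene ester, a strained and strongly activated acceptor. Ring A closes in the 6‑endo‑trig mode, which is enforced because attack at C5 gives an ester‑stabilised radical whereas the 5‑exo mode at C4 would give a cyclopropyl radical, and ring B closes in the 6‑exo‑dig mode. C10 is the only new stereocentre and is set relative to C9 in the first ring closure: in the chair‑like transition state the C9–H bond is expected to lie anti to the C10 methyl group, where any larger group would meet the axial hydrogen on C1 and the axial cyclopropane CH2 on C5, the side chain lies anti to the forming bond and the slim ethynyl group gauche to it, which is the arrangement that leads to the 9α‑H,10β‑methyl series and holds the alkyne next to C7 for the second closure. The step needs hydrogen‑atom transfer to go to the electron‑rich trisubstituted alkene and not to the electron‑poor tetrasubstituted enoate or the alkyne (the side‑chain alkene is left out on purpose), and it needs ring opening of 17 and alkyne capture by 18 to outrun reduction, which the stoichiometric iron, the slow silane addition and the high dilution are meant to secure.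

Step 11
Reactants: 20 tert-butyl (4aR,5S)-4a-methyl-6-methylidene-5-(2-{[tri(propan-2-yl)silyl]oxy}ethyl)-2,3,4,4a,5,6,7,8-octahydronaphthalene-1-carboxylate
Product: 22 tert-butyl (1S,4aR,5S,8aR)-1,4a-dimethyl-6-methylidene-5-(2-{[tri(propan-2-yl)silyl]oxy}ethyl)decahydronaphthalene-1-carboxylate, via lithium ester enolate 21 (not isolated)
Conditions: Li (2.2 equiv), t-BuOH (1 equiv), NH3/THF, −78 °C; MeI, −78 → −33 °C
Reagents that add atoms: iodomethane CI
Why: Dissolving‑metal reductive alkylation (Birch type) of the conjugated ester, in which protonation at C5 on the α face, anti to the angular C20 methyl group, should give the trans ring fusion and the enolate 21 is methylated at C4 from the equatorial α face, again anti to the axial C20 methyl group, so that the ester ends axial (C19) and the new methyl equatorial (C18).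

Step 12
Reactants: 22 tert-butyl (1S,4aR,5S,8aR)-1,4a-dimethyl-6-methylidene-5-(2-{[tri(propan-2-yl)silyl]oxy}ethyl)decahydronaphthalene-1-carboxylate
Product: 23 tert-butyl (1S,4aR,5S,8aR)-5-(2-hydroxyethyl)-1,4a-dimethyl-6-methylidenedecahydronaphthalene-1-carboxylate
Conditions: Bu4NF, THF, rt
Reagents that add atoms: none
Why: Fluoride cleavage of the triisopropylsilyl ether; the hindered tert‑butyl ester is inert.

Step 13
Reactants: 23 tert-butyl (1S,4aR,5S,8aR)-5-(2-hydroxyethyl)-1,4a-dimethyl-6-methylidenedecahydronaphthalene-1-carboxylate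
Product: 24 tert-butyl (1S,4aR,5S,8aR)-5-(2-iodoethyl)-1,4a-dimethyl-6-methylidenedecahydronaphthalene-1-carboxylate
Conditions: I2, PPh3, imidazole, CH2Cl2, 0 °C
Reagents that add atoms: iodine II
Why: Appel‑type iodination of the primary alcohol under neutral conditions that spare the exocyclic alkene.

Step 14
Reactants: 24 tert-butyl (1S,4aR,5S,8aR)-5-(2-iodoethyl)-1,4a-dimethyl-6-methylidenedecahydronaphthalene-1-carboxylate
Product: 25 tert-butyl (1S,4aR,5S,8aR)-5-(but-3-yn-1-yl)-1,4a-dimethyl-6-methylidenedecahydronaphthalene-1-carboxylate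
Conditions: LiC≡CH·H2NCH2CH2NH2, DMSO, rt
Reagents that add atoms: lithium acetylide–ethane-1,2-diamine complex [Li]C#C.NCCN
Why: SN2 alkylation of lithium acetylide by the primary iodide adds C13 and C14; the neopentyl tert‑butyl ester is too hindered to be attacked.

Step 15
Reactants: 25 tert-butyl (1S,4aR,5S,8aR)-5-(but-3-yn-1-yl)-1,4a-dimethyl-6-methylidenedecahydronaphthalene-1-carboxylate
Product: 27 tert-butyl (1S,4aR,5S,8aR)-5-[(3E)-5-hydroxy-3-methylpent-3-en-1-yl]-1,4a-dimethyl-6-methylidenedecahydronaphthalene-1-carboxylate, via alkenyldimethylalane 26 (not isolated)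
Conditions: AlMe3, Cp2ZrCl2 (25 mol %), CH2Cl2, 0 °C → rt; n-BuLi, (CH2O)n, THF, −30 °C → rt; aq potassium sodium tartrate
Reagents that add atoms: trimethylaluminium C[Al](C)C; paraformaldehyde (as formaldehyde) C=O
Why: Zirconium‑catalysed carboalumination (Negishi) adds CH3 and Al syn across the terminal alkyne with methyl on C13, and the alkenylalane 26 is hydroxymethylated as its ate complex with retention, which fixes the (13E) geometry.

Step 16
Reactants: 27 tert-butyl (1S,4aR,5S,8aR)-5-[(3E)-5-hydroxy-3-methylpent-3-en-1-yl]-1,4a-dimethyl-6-methylidenedecahydronaphthalene-1-carboxylate; 28 (9Z)-octadec-9-enoyl chloride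
Product: 29 tert-butyl (1S,4aR,5S,8aR)-1,4a-dimethyl-6-methylidene-5-[(3E)-3-methyl-5-{[(9Z)-octadec-9-enoyl]oxy}pent-3-en-1-yl]decahydronaphthalene-1-carboxylate
Conditions: pyridine, DMAP (cat.), CH2Cl2, 0 °C
Reagents that add atoms: none
Why: DMAP‑catalysed acylation of the primary allylic alcohol by the acid chloride; the (9Z) alkene of the acyl group takes no part.

Step 17
Reactants: 29 tert-butyl (1S,4aR,5S,8aR)-1,4a-dimethyl-6-methylidene-5-[(3E)-3-methyl-5-{[(9Z)-octadec-9-enoyl]oxy}pent-3-en-1-yl]decahydronaphthalene-1-carboxylate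
Product: 31 (1S,4aR,5S,8aR)-1,4a-dimethyl-6-methylidene-5-[(3E)-3-methyl-5-{[(9Z)-octadec-9-enoyl]oxy}pent-3-en-1-yl]decahydronaphthalene-1-carboxylic acid, via trimethylsilyl ester 30 (not isolated)
Conditions: Me3SiOTf, 2,6-lutidine, CH2Cl2, 0 °C; then pH 7 buffer
Reagents that add atoms: none
Why: Silyl triflate‑mediated cleavage of the tert‑butyl ester (loss of 2‑methylpropene, then hydrolysis of silyl ester 30) acts at the tert‑butyl group and not at the hindered acyl carbon, and the buffered, non‑protic conditions are chosen to spare the exocyclic alkene and the allylic oleate.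

Compound list
1 | 3-(trimethylsilyl)prop-2-ynal | C[Si](C)(C)C#CC=O | starting material
2 | 2-(triphenyl-λ5-phosphanylidene)propanal | CC(C=O)=P(c1ccccc1)(c1ccccc1)c1ccccc1 | starting material
3 | (2E)-2-methyl-5-(trimethylsilyl)pent-2-en-4-ynal | C[Si](C)(C)C#C/C=C(C)/C=O | intermediate
4 | tert-butyl 4-iodobutanoate | CC(C)(C)OC(=O)CCCI | starting material
5 | bis(4-tert-butoxy-4-oxobutyl)zinc | CC(C)(C)OC(=O)CCC[Zn]CCCC(=O)OC(C)(C)C | intermediate
6 | tert-butyl (5R,6E)-5-hydroxy-6-methyl-9-(trimethylsilyl)non-6-en-8-ynoate | CC(C)(C)OC(=O)CCC[C@@H](O)/C(C)=C/C#C[Si](C)(C)C | intermediate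
7 | mixed ketene acetal, tert-butyl (5R,6E)-5-[(1-ethoxyethenyl)oxy]-6-methyl-9-(trimethylsilyl)non-6-en-8-ynoate | C=C(OCC)O[C@H](CCCC(=O)OC(C)(C)C)/C(C)=C/C#C[Si](C)(C)C | intermediate
8 | 1-tert-butyl 9-ethyl (5E,7R)-6-methyl-7-[(trimethylsilyl)ethynyl]non-5-enedioate | CCOC(=O)C[C@@H](C#C[Si](C)(C)C)/C(C)=C/CCCC(=O)OC(C)(C)C | intermediate
9 | tert-butyl (5E,7R)-9-hydroxy-6-methyl-7-[(trimethylsilyl)ethynyl]non-5-enoate | OCC[C@@H](C#C[Si](C)(C)C)/C(C)=C/CCCC(=O)OC(C)(C)C | intermediate
10 | tert-butyl (5E,7R)-6-methyl-9-{[tri(propan-2-yl)silyl]oxy}-7-[(trimethylsilyl)ethynyl]non-5-enoate | CC(C)[Si](OCC[C@@H](C#C[Si](C)(C)C)/C(C)=C/CCCC(=O)OC(C)(C)C)(C(C)C)C(C)C | intermediate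
11 | potassium ester enolate of 10 | CC(C)[Si](OCC[C@@H](C#C[Si](C)(C)C)/C(C)=C/CCC=C(O[K])OC(C)(C)C)(C(C)C)C(C)C | intermediate
12 | tert-butyl (5E,7R)-2-hydroxy-6-methyl-9-{[tri(propan-2-yl)silyl]oxy}-7-[(trimethylsilyl)ethynyl]non-5-enoate (both C2 epimers) | CC(C)[Si](OCC[C@@H](C#C[Si](C)(C)C)/C(C)=C/CCC(O)C(=O)OC(C)(C)C)(C(C)C)C(C)C | intermediate
13 | tert-butyl (5E,7R)-6-methyl-2-oxo-9-{[tri(propan-2-yl)silyl]oxy}-7-[(trimethylsilyl)ethynyl]non-5-enoate | CC(C)[Si](OCC[C@@H](C#C[Si](C)(C)C)/C(C)=C/CCC(=O)C(=O)OC(C)(C)C)(C(C)C)C(C)C | intermediate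
14 | tert-butyl (5E,7R)-2-cyclopropylidene-6-methyl-9-{[tri(propan-2-yl)silyl]oxy}-7-[(trimethylsilyl)ethynyl]non-5-enoate | CC(C)[Si](OCC[C@@H](C#C[Si](C)(C)C)/C(C)=C/CCC(C(=O)OC(C)(C)C)=C1CC1)(C(C)C)C(C)C | intermediate
15 | tert-butyl (5E,7S)-2-cyclopropylidene-7-ethynyl-6-methyl-9-{[tri(propan-2-yl)silyl]oxy}non-5-enoate | CC(C)[Si](OCC[C@@H](C#C)/C(C)=C/CCC(C(=O)OC(C)(C)C)=C1CC1)(C(C)C)C(C)C | intermediate
16 | tertiary C10 radical (H added to C1 of 15) | CC(C)[Si](OCC[C@@H](C#C)[C](C)CCCC(C(=O)OC(C)(C)C)=C1CC1)(C(C)C)C(C)C | intermediate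
17 | spirocyclic α-ester radical (ring A closed, radical at C4, cyclopropane on C5) | CC(C)[Si](OCC[C@@H](C#C)[C@@]1(C)CCC[C](C(=O)OC(C)(C)C)C12CC2)(C(C)C)C(C)C | intermediate
18 | primary C7 radical (cyclopropane opened, C4=C5 ester restored) | CC(C)[Si](OCC[C@@H](C#C)[C@@]1(C)CCCC(C(=O)OC(C)(C)C)=C1C[CH2])(C(C)C)C(C)C | intermediate
19 | vinyl radical at C17 (ring B closed) | [CH]=C1CCC2=C(C(=O)OC(C)(C)C)CCC[C@]2(C)[C@H]1CCO[Si](C(C)C)(C(C)C)C(C)C | intermediate
20 | tert-butyl (4aR,5S)-4a-methyl-6-methylidene-5-(2-{[tri(propan-2-yl)silyl]oxy}ethyl)-2,3,4,4a,5,6,7,8-octahydronaphthalene-1-carboxylate | C=C1CCC2=C(C(=O)OC(C)(C)C)CCC[C@]2(C)[C@H]1CCO[Si](C(C)C)(C(C)C)C(C)C | intermediate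
21 | lithium ester enolate (C5 protonated, enolate at C4) | C=C1CC[C@@H]2[C@](C)(CCCC2=C(O[Li])OC(C)(C)C)[C@H]1CCO[Si](C(C)C)(C(C)C)C(C)C | intermediate
22 | tert-butyl (1S,4aR,5S,8aR)-1,4a-dimethyl-6-methylidene-5-(2-{[tri(propan-2-yl)silyl]oxy}ethyl)decahydronaphthalene-1-carboxylate | C=C1CC[C@@H]2[C@](C)(CCC[C@]2(C)C(=O)OC(C)(C)C)[C@H]1CCO[Si](C(C)C)(C(C)C)C(C)C | intermediate
23 | tert-butyl (1S,4aR,5S,8aR)-5-(2-hydroxyethyl)-1,4a-dimethyl-6-methylidenedecahydronaphthalene-1-carboxylate | C=C1CC[C@@H]2[C@](C)(CCC[C@]2(C)C(=O)OC(C)(C)C)[C@H]1CCO | intermediate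
24 | tert-butyl (1S,4aR,5S,8aR)-5-(2-iodoethyl)-1,4a-dimethyl-6-methylidenedecahydronaphthalene-1-carboxylate | C=C1CC[C@@H]2[C@](C)(CCC[C@]2(C)C(=O)OC(C)(C)C)[C@H]1CCI | intermediate
25 | tert-butyl (1S,4aR,5S,8aR)-5-(but-3-yn-1-yl)-1,4a-dimethyl-6-methylidenedecahydronaphthalene-1-carboxylate | C=C1CC[C@@H]2[C@](C)(CCC[C@]2(C)C(=O)OC(C)(C)C)[C@H]1CCC#C | intermediate
26 | (E)-alkenyldimethylalane from 25 (CH3 on C13, Al on C14) | C=C1CC[C@@H]2[C@](C)(CCC[C@]2(C)C(=O)OC(C)(C)C)[C@H]1CC/C(C)=C/[Al](C)C | intermediate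
27 | tert-butyl (1S,4aR,5S,8aR)-5-[(3E)-5-hydroxy-3-methylpent-3-en-1-yl]-1,4a-dimethyl-6-methylidenedecahydronaphthalene-1-carboxylate (tert-butyl isocupressate) | C=C1CC[C@@H]2[C@](C)(CCC[C@]2(C)C(=O)OC(C)(C)C)[C@H]1CC/C(C)=C/CO | intermediate
28 | (9Z)-octadec-9-enoyl chloride (oleoyl chloride) | CCCCCCCC/C=C\CCCCCCCC(=O)Cl | starting material
29 | tert-butyl (1S,4aR,5S,8aR)-1,4a-dimethyl-6-methylidene-5-[(3E)-3-methyl-5-{[(9Z)-octadec-9-enoyl]oxy}pent-3-en-1-yl]decahydronaphthalene-1-carboxylate | C=C1CC[C@@H]2[C@](C)(CCC[C@]2(C)C(=O)OC(C)(C)C)[C@H]1CC/C(C)=C/COC(=O)CCCCCCC/C=C\CCCCCCCC | intermediate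
30 | trimethylsilyl ester of 31 | C=C1CC[C@@H]2[C@](C)(CCC[C@]2(C)C(=O)O[Si](C)(C)C)[C@H]1CC/C(C)=C/COC(=O)CCCCCCC/C=C\CCCCCCCC | intermediate
31 | (1S,4aR,5S,8aR)-1,4a-dimethyl-6-methylidene-5-[(3E)-3-methyl-5-{[(9Z)-octadec-9-enoyl]oxy}pent-3-en-1-yl]decahydronaphthalene-1-carboxylic acid (isocupressic acid 15-oleate, CNP0287077.1) | C=C1CC[C@@H]2[C@](C)(CCC[C@]2(C)C(=O)O)[C@H]1CC/C(C)=C/COC(=O)CCCCCCC/C=C\CCCCCCCC | target

Total step count: 17. Longest linear sequence: 17 steps (1 → 31); compounds 2, 4 and 28 enter this single line.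

Steps most likely to fail

Step 10 (the step that carries the label). What may go wrong: hydrogen‑atom transfer to the strained enoate instead of the trisubstituted alkene, reduction of the α‑ester radical before the cyclopropane opens, reduction or a 1,5‑hydrogen shift of the primary radical before it reaches the alkyne, and weak facial control at C10 by the neighbouring C9 centre. The fallback uses known reactions and makes the two bonds one after the other. It sets out from 13. Wittig olefination with the ylide from [3-(tert-butyldimethylsilyloxy)propyl]triphenylphosphonium bromide and NaN(SiMe3)2 gives the trisubstituted enoate F1. Fe(acac)3/PhSiH3 then effects the established hydrogen‑atom‑transfer 6‑endo Giese cyclisation (C5–C10) to the ring A ester F2, and LiN(iPr)2/MeI methylates C4 anti to the C10 methyl group to give the quaternary ester F3. K2CO3/MeOH frees the alkyne to give F4, camphorsulfonic acid/MeOH removes only the tert‑butyldimethylsilyl group to give the primary alcohol F5, and I2/PPh3/imidazole gives the iodide F6. Bu3SnH/AIBN closes ring B by a 6‑exo‑dig radical cyclisation (C7–C8), which comes back to the route at 22.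

Step 11. What may go wrong: over‑reduction of the ester, protonation at C5 from the wrong face, or O‑ instead of C‑methylation of the hindered enolate. The fallback separates reduction from alkylation and avoids the dissolving metal. It sets out from 20: conjugate reduction with SmI2/HMPA/t‑BuOH in THF gives the saturated ester F7 (trans ring fusion expected from the same anti‑to‑methyl protonation; the C4 epimers are of no consequence). In a separate operation F7 is enolised with LiN(iPr)2 and alkylated with MeI, which returns to the route at 22.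

Step 8. What may go wrong: enolisation of the α‑keto ester by the basic, non‑stabilised ylide, or conjugate addition of the ylide to the strained enoate once it has formed. The fallback inverts the roles of the two partners and bypasses steps 6 to 8. It sets out from 10: the enolate (LiN(iPr)2) is brominated with CBr4 to the α‑bromo ester F8, and PPh3 followed by aqueous NaOH gives the stabilised ylide F9. F9 is condensed with (1‑ethoxycyclopropoxy)trimethylsilane (benzoic acid cat., toluene, 90 °C; cyclopropanone formed in situ) to reach 14.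

Further compounds
F1 | step 10 | tert-butyl (5E,7R)-2-[3-(tert-butyldimethylsilyloxy)propylidene]-6-methyl-9-{[tri(propan-2-yl)silyl]oxy}-7-[(trimethylsilyl)ethynyl]non-5-enoate | CC(C)[Si](OCC[C@@H](C#C[Si](C)(C)C)/C(C)=C/CCC(C(=O)OC(C)(C)C)=CCCO[Si](C)(C)C(C)(C)C)(C(C)C)C(C)C
F2 | step 10 | ring A ester, tert-butyl 2-[2-(tert-butyldimethylsilyloxy)ethyl]-3-methyl-3-[5-{[tri(propan-2-yl)silyl]oxy}-1-(trimethylsilyl)pent-1-yn-3-yl]cyclohexane-1-carboxylate (C5, C9, C10 as in 22; C4 epimers) | CC(C)[Si](OCC[C@@H](C#C[Si](C)(C)C)[C@@]1(C)CCCC(C(=O)OC(C)(C)C)[C@@H]1CCO[Si](C)(C)C(C)(C)C)(C(C)C)C(C)C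
F3 | step 10 | C4-methylated ring A ester (C4, C5, C9, C10 as in 22) | CC(C)[Si](OCC[C@@H](C#C[Si](C)(C)C)[C@@]1(C)CCC[C@](C)(C(=O)OC(C)(C)C)[C@@H]1CCO[Si](C)(C)C(C)(C)C)(C(C)C)C(C)C
F4 | step 10 | terminal alkyne from F3 | CC(C)[Si](OCC[C@@H](C#C)[C@@]1(C)CCC[C@](C)(C(=O)OC(C)(C)C)[C@@H]1CCO[Si](C)(C)C(C)(C)C)(C(C)C)C(C)C
F5 | step 10 | primary C7 alcohol from F4 | CC(C)[Si](OCC[C@@H](C#C)[C@@]1(C)CCC[C@](C)(C(=O)OC(C)(C)C)[C@@H]1CCO)(C(C)C)C(C)C
F6 | step 10 | primary C7 iodide from F5 | CC(C)[Si](OCC[C@@H](C#C)[C@@]1(C)CCC[C@](C)(C(=O)OC(C)(C)C)[C@@H]1CCI)(C(C)C)C(C)C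
F7 | step 11 | tert-butyl (4aR,5S,8aR)-4a-methyl-6-methylidene-5-(2-{[tri(propan-2-yl)silyl]oxy}ethyl)decahydronaphthalene-1-carboxylate (C1 epimers) | C=C1CC[C@@H]2[C@](C)(CCCC2C(=O)OC(C)(C)C)[C@H]1CCO[Si](C(C)C)(C(C)C)C(C)C
F8 | step 8 | tert-butyl (5E,7R)-2-bromo-6-methyl-9-{[tri(propan-2-yl)silyl]oxy}-7-[(trimethylsilyl)ethynyl]non-5-enoate | CC(C)[Si](OCC[C@@H](C#C[Si](C)(C)C)/C(C)=C/CCC(Br)C(=O)OC(C)(C)C)(C(C)C)C(C)C
F9 | step 8 | tert-butyl (5E,7R)-6-methyl-9-{[tri(propan-2-yl)silyl]oxy}-2-(triphenyl-λ5-phosphanylidene)-7-[(trimethylsilyl)ethynyl]non-5-enoate | CC(C)[Si](OCC[C@@H](C#C[Si](C)(C)C)/C(C)=C/CCC(C(=O)OC(C)(C)C)=P(c1ccccc1)(c1ccccc1)c1ccccc1)(C(C)C)C(C)C
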